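## Structural features

The target 20 is a flavone: benzene ring A is fused along C4a–C8a to the 4-pyranone ring C (O1, C2, C3, C4), and aryl ring B is bonded to C2. Ring A is fully substituted and carries five contiguous oxygens (O1 at C8a, OMe at C8, OH at C7, OMe at C6, OH at C5) with the C4 carbonyl carbon on C4a. Ring B is a 3,5-dihydroxy-4-methoxyphenyl group. There is no stereocentre, so no stereocentres stand next to each other and the whole problem is one of constitution. Fragile groups are the four free phenols on electron-rich rings, the pyranone (opened at C2 by hydroxide or alkoxide), the three methyl ethers that must survive deprotection, and the electron-rich hydroxybenzoic acids on the way, which can lose CO2 in acid. The real difficulty is the hexasubstituted ring A: three hydroxyl oxygens must be told apart from two methoxy oxygens and the acyl carbon placed on the one remaining carbon. If O1 and the C5 oxygen are taken together, ring A is symmetric about the C7···C4a axis, so a symmetric ring A building block can be used. The key step exploits that C3 is the only CH of ring C and lies between C4 (on C4a) and C2 (on O1 and ring B), both at the carboxylic acid oxidation level; a ring A salicylic acid esterified on its phenol oxygen by the ring B acid therefore holds every atom of ring C except C3.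

## Logic of the disconnections

20 to 18 (through 19): three O–CH2Ph bonds and one O–Si bond are cut. The four phenols would quench any ylide and make every intermediate polar and oxidisable, so they are masked up to the end. The forward step must spare three methyl ethers and the C2=C3 bond, which fluoride followed by hydrogenolysis does; both operations are run in one flask.

18 to 12 and 16 (through 17): the C3–C4 single bond and the C2=C3 double bond are cut, which opens ring C and removes C3. This turns a flavone into an ester of two carboxylic acids plus a one-carbon ylide, with C2 and C4 both at the acid oxidation level and O1 already in place. The forward step needs the ylide to attack the silyl ester before the aryl ester, and a substrate free of acidic protons.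

12 to 11: two O–Si bonds are cut. One silylating agent installs both the activated ester and the protection of the remaining ring A hydroxyl. The forward step must be non-nucleophilic so that the aryl ester is not cleaved.

11 to 6 and 9 (through 10): the ester C–O bond that becomes O1–C2 is cut. This is the convergent point where rings A and B meet. Because the two hydroxyls of 6 are equivalent by symmetry, either one gives the same product and acyl migration between them changes nothing. The forward step must stop after one acylation.

6 to 5: the bond from the ring carbon (future C4a) to the carboxyl carbon (future C4) is cut. The only unsubstituted ring carbon of 5 lies between the two hydroxyls, so carboxylation has no regiochemical choice.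

5 to 3 (through 4), then 3 to 2 and 2 to 1: two aryl C–O bonds are cut back to C–Br bonds, then to C–H bonds, and the O–benzyl bond is cut last. Capping the phenol of 1 first is essential, as otherwise bromination would go para to the free hydroxyl. The forward oxidation of the boron intermediate must be mild enough for an electron-rich resorcinol.

9 to 7 (through 8): two phenolic O–benzyl bonds are cut; the transient ester is removed in the same flask.

16 to 13 (through 14 and 15): the C–Si bond of the ylide is cut; the forward step needs a base that does not attack silicon, which is why the unsilylated ylide itself serves as base.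

## Other disconnections considered

Alternative 1: The cut is at C4–C4a and O1–C2, so ring C is assembled in one operation from 5 and the ring B aroylacetate A2 (ethyl 3-[3,5-bis(benzyloxy)-4-methoxyphenyl]-3-oxopropanoate, one step from 9 by malonate half-ester acylation). The forward key step is an uncatalysed thermal condensation (neat or in diphenyl ether, well above 200 °C). A2 would lose ethanol to an aroylketene that acylates the ring carbon of 5 between the two hydroxyls, and the diketone so formed would close O1–C2 with loss of water to give A1, which is the same compound as 19.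
- In its favour: no carboxylation, no silyl groups and no phosphorus waste; the symmetry of 5 removes any regiochemical question; A1 needs only hydrogenolysis.
- Against it here: the temperature is hard on three benzyl aryl ethers and on a pentaoxygenated resorcinol (benzyl migration to carbon, oxidation); A2 can self-condense or decarboxylate; the Pechmann-type closure to a 4-arylcoumarin is a competing constitutional outcome.
- Comparison: on structure the two plans are equal, since both use 5 and 9 and the same symmetry. On step economy the alternative is the better, by about three steps. On mechanism the chosen plan is the better, since it forms C3–C4 and C2=C3 in two discrete polar events below 70 °C with no chromone/coumarin ambiguity.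

Alternative 2: The cut is at the C6–OMe and C8–OMe aryl–oxygen bonds; both methoxy groups are introduced on a finished flavone. The parent A3 (2-[3,5-bis(benzyloxy)-4-methoxyphenyl]-5,7-dihydroxychromen-4-one) would be dibrominated ortho to its phenols to A4 (the 6,8-dibromo compound). The forward key step treats A4 with sodium methoxide and CuBr (monovalent copper) in DMF–methanol, replacing both bromines in an Ullmann-type coupling to give A5 (2-[3,5-bis(benzyloxy)-4-methoxyphenyl]-5,7-dihydroxy-6,8-dimethoxychromen-4-one).
- In its favour: ring A would start from cheap, only tri-oxygenated material; the phenols dictate the bromination sites; base-induced ring opening and reclosure, which can exchange C6 and C8 substituents, is harmless because the ring A pattern is symmetric.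
- Against it here: two substitutions are needed at carbons flanked on both sides by oxygen, on a bis-phenoxide. Hydrodebromination can compete at each, and its products would be hard to separate from A5. Hot methoxide can also open the pyranone at C2.
- Comparison: on starting-material cost the alternative is the better. On step count it is about equal. On mechanism the chosen plan is the better, because all five ring A oxygens are fixed by step 3 and no C–O bond is made on the heterocycle, whereas the alternative puts its main risk in a twofold copper coupling two steps from the end.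

Alternative 3: The cut is at O1–C8a. The forward key step cyclizes the 2-bromoaryl 1,3-diketone A6 (1-[2,4-bis(benzyloxy)-6-bromo-3,5-dimethoxyphenyl]-3-[3,5-bis(benzyloxy)-4-methoxyphenyl]propane-1,3-dione) with CuI (monovalent copper) and K2CO3 in DMF. The enol oxygen attacks C8a with loss of bromide, forming a six-membered ring and giving A7 (5,7-bis(benzyloxy)-2-[3,5-bis(benzyloxy)-4-methoxyphenyl]-6,8-dimethoxychromen-4-one).
- In its favour: the bromine fixes the regiochemistry; the closure is a well-known intramolecular O-arylation; A7 is perbenzylated, so one hydrogenolysis ends the synthesis without any silyl removal.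
- Against it here: in A6 the two neighbours of the acyl carbon differ (Br and OBn), so the symmetry of ring A is lost and ring A has to be desymmetrized. The diketone must be made from a doubly ortho-substituted aryl ketone. The C8a–Br bond is electron-rich and flanked by OMe and acyl, which slows copper insertion and invites hydrodehalogenation.
- Comparison: on the endgame the alternative is the better. On the ring closure itself the two are equal, both being intramolecular six-membered closures with fixed regiochemistry. On step economy and on use of symmetry the chosen plan is the better, by two to three steps.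

Key step: step 9

Remark on the chemistry: 1, 7 and 13 are taken as purchased; benzyl bromide, N-bromosuccinimide, bis(pinacolato)diboron, oxalyl chloride, tert-butyldimethylsilyl triflate and chlorotrimethylsilane are treated as reagents and carry no number.

Remark on the structures: 12 and 18 were checked atom by atom against the numbering of 20 (benzoate C2–O becomes O1, C3 becomes C8, C4 becomes C7, C5 becomes C6, C6 becomes C5) and need no correction. The silyl pattern of 12 is kept, because one reagent then installs both the activated ester and the phenol protection. The refinements are: acylation before silylation on the symmetric acid 6, a non-nucleophilic silylation, and removal of the phenolic silyl group in the final flask.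

## Route

Step 1
Reactants: 1 2,6-dimethoxyphenol
Product: 2 2-(benzyloxy)-1,3-dimethoxybenzene
Conditions: BnBr, K2CO3, DMF, 60 °C
Reagents that add atoms: benzyl bromide, BrCc1ccccc1
Why: Williamson ether synthesis on the phenoxide; the benzyl group caps the hydroxyl so that it no longer directs electrophiles to its para position, and it is removable at the end with the ring B benzyl groups.

Step 2
Reactants: 2 2-(benzyloxy)-1,3-dimethoxybenzene
Product: 3 3-(benzyloxy)-1,5-dibromo-2,4-dimethoxybenzene
Conditions: NBS (2.1 equiv), MeCN, 0 °C to rt, dark
Reagents that add atoms: N-bromosuccinimide, O=C1CCC(=O)N1Br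
Why: Electrophilic aromatic bromination; the two outer methoxy groups direct ortho/para, while the central benzyloxy group is twisted out of the ring plane and contributes little, so both bromines should enter at C4 and C6 of 2 (each ortho to one methoxy and para to the other) and the position para to the benzyloxy group should stay free.

Step 3
Reactants: 3 3-(benzyloxy)-1,5-dibromo-2,4-dimethoxybenzene
Product: 5 5-(benzyloxy)-4,6-dimethoxybenzene-1,3-diol, via bis(pinacolboronate) 4 (not isolated)
Conditions: B2pin2 (2.6 equiv), Pd(dppf)Cl2 (5 mol %), KOAc, 1,4-dioxane, 90 °C; filter; then 30% H2O2, aq NaOH, THF, 0 °C, argon; H3O+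
Reagents that add atoms: bis(pinacolato)diboron, CC1(C)OB(OC1(C)C)B1OC(C)(C)C(C)(C)O1 (boron and pinacol of 4 only); hydrogen peroxide, OO (the two hydroxyl oxygens of 5)
Why: Twofold Miyaura borylation (zerovalent palladium inserts into each C–Br bond, acetate-assisted transmetalation, reductive elimination) followed by oxidation of each C–B bond through hydroperoxide addition and 1,2-aryl shift from boron to oxygen; each bromide has only one ortho substituent, and the benzyl and methyl ethers are inert to both stages.

Step 4
Reactants: 5 5-(benzyloxy)-4,6-dimethoxybenzene-1,3-diol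
Product: 6 4-(benzyloxy)-2,6-dihydroxy-3,5-dimethoxybenzoic acid
Conditions: KHCO3 (4 equiv), CO2 (5 bar), DMF, 110 °C; then 1 M HCl, 0 °C
Reagents that add atoms: carbon dioxide, O=C=O (supplied as gas and by potassium hydrogen carbonate, [K+].OC([O-])=O)
Why: Kolbe–Schmitt carboxylation of a resorcinolate; the only unsubstituted ring carbon lies ortho to both phenoxide oxygens, so there is no regiochemical choice, and cold acidification limits decarboxylation of the electron-rich acid.

Step 5
Reactants: 7 3,5-dihydroxy-4-methoxybenzoic acid
Product: 9 3,5-bis(benzyloxy)-4-methoxybenzoic acid, via benzyl ester 8 (not isolated)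
Conditions: BnBr (3.3 equiv), K2CO3, DMF, 60 °C; then NaOH, MeOH–H2O, 70 °C; HCl
Reagents that add atoms: benzyl bromide, BrCc1ccccc1; sodium hydroxide, [Na+].[OH-] (one carboxyl oxygen of 9)
Why: Exhaustive Williamson benzylation of both phenols and the carboxylate, then saponification, which cleaves only the benzyl ester and leaves the two aryl benzyl ethers.

Step 6
Reactants: 6 4-(benzyloxy)-2,6-dihydroxy-3,5-dimethoxybenzoic acid; 9 3,5-bis(benzyloxy)-4-methoxybenzoic acid
Product: 11 4-(benzyloxy)-2-{[3,5-bis(benzyloxy)-4-methoxybenzoyl]oxy}-6-hydroxy-3,5-dimethoxybenzoic acid, via acid chloride 10 (not isolated)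
Conditions: 9, (COCl)2, DMF (cat.), CH2Cl2, 0 °C to rt, evaporate; then 6 (1.1 equiv), iPr2NEt (2.3 equiv), DMAP (5 mol %), CH2Cl2, −20 °C to rt
Reagents that add atoms: oxalyl chloride, O=C(Cl)C(=O)Cl (chlorine of 10 only; no reagent atom remains in 11)
Why: Acid chloride formation through the chloroiminium ion, then O-acylation of the salicylate (Schotten–Baumann-type acyl transfer, relayed by the carboxylate to a neighbouring phenol oxygen or direct); the two hydroxyls of 6 are equivalent by symmetry so only one constitutional isomer can form, and 10 as the limiting partner at low temperature should hold the reaction at one acyl group, the surplus of polar 6 being removed by extraction.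

Step 7
Reactants: 11 4-(benzyloxy)-2-{[3,5-bis(benzyloxy)-4-methoxybenzoyl]oxy}-6-hydroxy-3,5-dimethoxybenzoic acid
Product: 12 tert-butyldimethylsilyl 4-(benzyloxy)-2-{[3,5-bis(benzyloxy)-4-methoxybenzoyl]oxy}-6-[(tert-butyldimethylsilyl)oxy]-3,5-dimethoxybenzoate
Conditions: TBSOTf (2.4 equiv), 2,6-lutidine, CH2Cl2, −78 to 0 °C; cold aq NaHCO3, rapid filtration through Et3N-treated silica
Reagents that add atoms: tert-butyldimethylsilyl trifluoromethanesulfonate, CC(C)(C)[Si](C)(C)OS(=O)(=O)C(F)(F)F
Why: O-silylation of the carboxylic acid and of the hindered, hydrogen-bonded phenol by a silyl triflate; the hindered pyridine base is not nucleophilic, so the activated aryl ester should not be cleaved as it could be by imidazole.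

Step 8
Reactants: 13 methyltriphenylphosphonium bromide
Product: 16 (trimethylsilyl)methylenetriphenylphosphorane, via methylenetriphenylphosphorane 14 (not isolated), via (trimethylsilylmethyl)triphenylphosphonium chloride 15 (not isolated)
Conditions: NaN(SiMe3)2 (1.0 equiv per 13), THF, 0 °C to rt; Me3SiCl (0.5 equiv per 13), 0 °C to rt; filtration under argon, solution used directly
Reagents that add atoms: chlorotrimethylsilane, C[Si](C)(C)Cl
Why: Deprotonation to the methylene ylide, C-silylation of half of it, and transylidation in which the second half of 14 deprotonates 15; the α-silyl phosphonium salt is the stronger acid, so the equilibrium lies on the side of 16, and no alkyllithium that could attack silicon is present.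

Step 9
Reactants: 12 tert-butyldimethylsilyl 4-(benzyloxy)-2-{[3,5-bis(benzyloxy)-4-methoxybenzoyl]oxy}-6-[(tert-butyldimethylsilyl)oxy]-3,5-dimethoxybenzoate; 16 (trimethylsilyl)methylenetriphenylphosphorane
Product: 18 7-(benzyloxy)-2-[3,5-bis(benzyloxy)-4-methoxyphenyl]-5-[(tert-butyldimethylsilyl)oxy]-6,8-dimethoxychromen-4-one, via acylphosphorane 17 (not isolated)
Conditions: 16 (1.2 equiv, added slowly), THF, 0 °C to rt, then reflux
Reagents that add atoms: none
Why: The ylide carbon of 16 adds to the silyl ester carbonyl of 12 (future C4), the tetrahedral adduct expels tert-butyldimethylsilanolate, and this silanolate removes the trimethylsilyl group from the α-silyl acylphosphonium ion, giving the stabilized acylphosphorane 17 with the C3–C4 bond in place. On heating, the ylide carbon of 17 adds to the neighbouring aryl ester carbonyl (future C2) and the oxaphosphetane loses Ph3PO to form C2=C3, the ester oxygen becoming O1. The closest known reaction type is the acylation of silylated phosphorus ylides by silyl esters followed by intramolecular ester Wittig olefination, established as a flavone synthesis for silyl esters of O-aroylsalicylic acids. Ring C closes in a 6-exo-trig mode (ylide carbon onto an ester carbonyl whose oxygen stays outside the new ring), and formation of the conjugated pyranone makes the closure irreversible. No stereocentre is formed and the endocyclic C2=C3 bond has only one possible geometry. The selectivity needed is attack at the silyl ester before the aryl ester: the silyl ester should be the better acyl donor because silanolate departure is made irreversible by the desilylation, and because its carbonyl, twisted out of the ring plane by two ortho groups, is not deactivated by conjugation, whereas the aroyl carbonyl is conjugated with the trialkoxyphenyl ring B. The silyl ether on the remaining ring A oxygen ensures that 16 meets no acidic proton, and 17 is too stabilized to be acylated a second time. Slow addition of near-stoichiometric 16 at 0 °C keeps free ylide away from the aryl ester once the acylation is over.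

Step 10
Reactants: 18 7-(benzyloxy)-2-[3,5-bis(benzyloxy)-4-methoxyphenyl]-5-[(tert-butyldimethylsilyl)oxy]-6,8-dimethoxychromen-4-one
Product: 20 5,7-dihydroxy-2-(3,5-dihydroxy-4-methoxyphenyl)-6,8-dimethoxychromen-4-one, via 5-hydroxyflavone tribenzyl ether 19 (not isolated)
Conditions: Bu4NF (1.1 equiv), AcOH (1.1 equiv), THF, 0 °C; then MeOH, 10% Pd/C, H2 (1 atm), rt
Reagents that add atoms: none
Why: Fluoride cleaves the aryl silyl ether readily because the phenoxide next to C4=O is a good leaving group, and heterogeneous hydrogenolysis then removes the three aryl benzyl ethers; the methyl ethers are untouched and the C2=C3 bond of the pyranone, a vinylogous ester, should resist hydrogenation at 1 atm and room temperature, so the product is the target.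

## Compound list

1 | 2,6-dimethoxyphenol | COc1cccc(OC)c1O | starting material
2 | 2-(benzyloxy)-1,3-dimethoxybenzene | COc1cccc(OC)c1OCc1ccccc1 | intermediate
3 | 3-(benzyloxy)-1,5-dibromo-2,4-dimethoxybenzene | COc1c(Br)cc(Br)c(OC)c1OCc1ccccc1 | intermediate
4 | 2,2'-[5-(benzyloxy)-4,6-dimethoxy-1,3-phenylene]bis(4,4,5,5-tetramethyl-1,3,2-dioxaborolane) | COc1c(B2OC(C)(C)C(C)(C)O2)cc(B2OC(C)(C)C(C)(C)O2)c(OC)c1OCc1ccccc1 | intermediate (not isolated)
5 | 5-(benzyloxy)-4,6-dimethoxybenzene-1,3-diol | COc1c(O)cc(O)c(OC)c1OCc1ccccc1 | intermediate
6 | 4-(benzyloxy)-2,6-dihydroxy-3,5-dimethoxybenzoic acid | COc1c(O)c(C(=O)O)c(O)c(OC)c1OCc1ccccc1 | intermediate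
7 | 3,5-dihydroxy-4-methoxybenzoic acid | COc1c(O)cc(C(=O)O)cc1O | starting material
8 | benzyl 3,5-bis(benzyloxy)-4-methoxybenzoate | COc1c(OCc2ccccc2)cc(C(=O)OCc2ccccc2)cc1OCc1ccccc1 | intermediate (not isolated)
9 | 3,5-bis(benzyloxy)-4-methoxybenzoic acid | COc1c(OCc2ccccc2)cc(C(=O)O)cc1OCc1ccccc1 | intermediate
10 | 3,5-bis(benzyloxy)-4-methoxybenzoyl chloride | COc1c(OCc2ccccc2)cc(C(=O)Cl)cc1OCc1ccccc1 | intermediate (not isolated)
11 | 4-(benzyloxy)-2-{[3,5-bis(benzyloxy)-4-methoxybenzoyl]oxy}-6-hydroxy-3,5-dimethoxybenzoic acid | COc1c(OCc2ccccc2)cc(C(=O)Oc2c(OC)c(OCc3ccccc3)c(OC)c(O)c2C(=O)O)cc1OCc1ccccc1 | intermediate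
12 | tert-butyldimethylsilyl 4-(benzyloxy)-2-{[3,5-bis(benzyloxy)-4-methoxybenzoyl]oxy}-6-[(tert-butyldimethylsilyl)oxy]-3,5-dimethoxybenzoate | COc1c(OCc2ccccc2)cc(C(=O)Oc2c(OC)c(OCc3ccccc3)c(OC)c(O[Si](C)(C)C(C)(C)C)c2C(=O)O[Si](C)(C)C(C)(C)C)cc1OCc1ccccc1 | intermediate
13 | methyltriphenylphosphonium bromide | C[P+](c1ccccc1)(c1ccccc1)c1ccccc1.[Br-] | starting material
14 | methylenetriphenylphosphorane | C=P(c1ccccc1)(c1ccccc1)c1ccccc1 | intermediate (not isolated)
15 | (trimethylsilylmethyl)triphenylphosphonium chloride | C[Si](C)(C)C[P+](c1ccccc1)(c1ccccc1)c1ccccc1.[Cl-] | intermediate (not isolated)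
16 | (trimethylsilyl)methylenetriphenylphosphorane | C[Si](C)(C)C=P(c1ccccc1)(c1ccccc1)c1ccccc1 | intermediate
17 | 5-(benzyloxy)-3-[(tert-butyldimethylsilyl)oxy]-4,6-dimethoxy-2-[(triphenylphosphoranylidene)acetyl]phenyl 3,5-bis(benzyloxy)-4-methoxybenzoate | COc1c(OCc2ccccc2)cc(C(=O)Oc2c(OC)c(OCc3ccccc3)c(OC)c(O[Si](C)(C)C(C)(C)C)c2C(=O)C=P(c2ccccc2)(c2ccccc2)c2ccccc2)cc1OCc1ccccc1 | intermediate (not isolated)
18 | 7-(benzyloxy)-2-[3,5-bis(benzyloxy)-4-methoxyphenyl]-5-[(tert-butyldimethylsilyl)oxy]-6,8-dimethoxychromen-4-one | COc1c(OCc2ccccc2)cc(-c2cc(=O)c3c(O[Si](C)(C)C(C)(C)C)c(OC)c(OCc4ccccc4)c(OC)c3o2)cc1OCc1ccccc1 | intermediate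
19 | 7-(benzyloxy)-2-[3,5-bis(benzyloxy)-4-methoxyphenyl]-5-hydroxy-6,8-dimethoxychromen-4-one | COc1c(OCc2ccccc2)cc(-c2cc(=O)c3c(O)c(OC)c(OCc4ccccc4)c(OC)c3o2)cc1OCc1ccccc1 | intermediate (not isolated)
20 | 5,7-dihydroxy-2-(3,5-dihydroxy-4-methoxyphenyl)-6,8-dimethoxychromen-4-one | COc1c(O)cc(-c2cc(=O)c3c(O)c(OC)c(O)c(OC)c3o2)cc1O | target

## Step count and least certain steps

Total step count: 10. Longest linear sequence: 8 steps (steps 1, 2, 3, 4, 6, 7, 9 and 10); step 5 (ring B) joins at step 6 and step 8 (ylide) joins at step 9.

Step 9 (key step). The most likely failure is misdirected acylation: the silyl ester carbonyl is flanked by two ortho substituents, so the bulky ylide may add instead to the more exposed aroyl carbonyl, transferring the ring B acyl group to phosphorus and releasing the ring A phenoxide. Fallback, setting out from 12: oxalyl chloride with catalytic DMF in CH2Cl2 would exchange the silyl ester for the acid chloride, 4-(benzyloxy)-2-{[3,5-bis(benzyloxy)-4-methoxybenzoyl]oxy}-6-[(tert-butyldimethylsilyl)oxy]-3,5-dimethoxybenzoyl chloride F1, under neutral conditions. Two equivalents of the smaller, unsilylated ylide 14 at −78 °C (one as nucleophile, one as base) should then be acylated by the far more electrophilic acid chloride in preference to the aryl ester. This gives 17, where the route is rejoined; heating closes ring C to 18.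

Step 6. The most likely failure is over-acylation: because the two hydroxyls of 6 are equivalent, a second aroyl group can enter and leave a mixture of unreacted, mono- and bis-acylated acid. Fallback, setting out from 6 and coming back at 20, in which the two hydroxyls are told apart before the acylation:
- Acetone, SOCl2 and catalytic DMAP in 1,2-dimethoxyethane would tie the carboxyl group and one hydroxyl into the acetonide 7-(benzyloxy)-5-hydroxy-6,8-dimethoxy-2,2-dimethyl-4H-1,3-benzodioxin-4-one F2.
- Benzyl bromide and K2CO3 in DMF would give 5,7-bis(benzyloxy)-6,8-dimethoxy-2,2-dimethyl-4H-1,3-benzodioxin-4-one F3.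
- KOH in aqueous DMSO would open the dioxinone to 2,4-bis(benzyloxy)-6-hydroxy-3,5-dimethoxybenzoic acid F4, which has a single phenol.
- Acylation with 10 would give 2,4-bis(benzyloxy)-6-{[3,5-bis(benzyloxy)-4-methoxybenzoyl]oxy}-3,5-dimethoxybenzoic acid F5.
- One equivalent of silyl triflate would give tert-butyldimethylsilyl 2,4-bis(benzyloxy)-6-{[3,5-bis(benzyloxy)-4-methoxybenzoyl]oxy}-3,5-dimethoxybenzoate F6.
- The same ylide sequence with 16 would give 5,7-bis(benzyloxy)-2-[3,5-bis(benzyloxy)-4-methoxyphenyl]-6,8-dimethoxychromen-4-one F7 (the same structure as A7).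
- Hydrogenolysis over Pd/C would then give 20 without a fluoride stage.
This fallback costs two more steps in the longest sequence.

Step 4. The most likely failure is loss of the new carboxyl group: Kolbe–Schmitt carboxylation is reversible, and the electron-rich acid can undergo protodecarboxylation during acidification. Fallback, setting out from 3 and coming back at 6, which installs the carboxyl carbon irreversibly before the hydroxyls exist: LiN(iPr)2 in THF at −78 °C would remove the ring proton between the two bromines (the only ring hydrogen, so no halogen migration is possible), and CO2 would trap the aryllithium as 4-(benzyloxy)-2,6-dibromo-3,5-dimethoxybenzoic acid F8. Carboxylate-assisted hydroxylation of both ortho C–Br bonds with CuI (monovalent copper) in aqueous NaOH at 90 °C, followed by cold acidification, would then give 6.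

Step 3. The most likely failures are hydrodebromination during the slower second borylation and over-oxidation of the electron-rich resorcinol under basic peroxide. Fallback, setting out from 3 and coming back at 5 with no new compound: direct palladium-catalysed C–O coupling with hydroxide (Pd2(dba)3, zerovalent palladium, with 2-di-tert-butylphosphino-2',4',6'-triisopropylbiphenyl and KOH in 1,4-dioxane–water at 100 °C under argon, then acidification). This avoids both the boron intermediate and the peroxide.

## Further compounds

F1 | step 9 | 4-(benzyloxy)-2-{[3,5-bis(benzyloxy)-4-methoxybenzoyl]oxy}-6-[(tert-butyldimethylsilyl)oxy]-3,5-dimethoxybenzoyl chloride | COc1c(OCc2ccccc2)cc(C(=O)Oc2c(OC)c(OCc3ccccc3)c(OC)c(O[Si](C)(C)C(C)(C)C)c2C(=O)Cl)cc1OCc1ccccc1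
F2 | step 6 | 7-(benzyloxy)-5-hydroxy-6,8-dimethoxy-2,2-dimethyl-4H-1,3-benzodioxin-4-one | COc1c(O)c2C(=O)OC(C)(C)Oc2c(OC)c1OCc1ccccc1
F3 | step 6 | 5,7-bis(benzyloxy)-6,8-dimethoxy-2,2-dimethyl-4H-1,3-benzodioxin-4-one | COc1c(OCc2ccccc2)c2C(=O)OC(C)(C)Oc2c(OC)c1OCc1ccccc1
F4 | step 6 | 2,4-bis(benzyloxy)-6-hydroxy-3,5-dimethoxybenzoic acid | COc1c(OCc2ccccc2)c(C(=O)O)c(O)c(OC)c1OCc1ccccc1
F5 | step 6 | 2,4-bis(benzyloxy)-6-{[3,5-bis(benzyloxy)-4-methoxybenzoyl]oxy}-3,5-dimethoxybenzoic acid | COc1c(OCc2ccccc2)cc(C(=O)Oc2c(OC)c(OCc3ccccc3)c(OC)c(OCc3ccccc3)c2C(=O)O)cc1OCc1ccccc1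
F6 | step 6 | tert-butyldimethylsilyl 2,4-bis(benzyloxy)-6-{[3,5-bis(benzyloxy)-4-methoxybenzoyl]oxy}-3,5-dimethoxybenzoate | COc1c(OCc2ccccc2)cc(C(=O)Oc2c(OC)c(OCc3ccccc3)c(OC)c(OCc3ccccc3)c2C(=O)O[Si](C)(C)C(C)(C)C)cc1OCc1ccccc1
F7 | step 6 | 5,7-bis(benzyloxy)-2-[3,5-bis(benzyloxy)-4-methoxyphenyl]-6,8-dimethoxychromen-4-one | COc1c(OCc2ccccc2)cc(-c2cc(=O)c3c(OCc4ccccc4)c(OC)c(OCc4ccccc4)c(OC)c3o2)cc1OCc1ccccc1
F8 | step 4 | 4-(benzyloxy)-2,6-dibromo-3,5-dimethoxybenzoic acid | COc1c(Br)c(C(=O)O)c(Br)c(OC)c1OCc1ccccc1
F0 | step 3 | none | none
A1 | alternative 1 | 7-(benzyloxy)-2-[3,5-bis(benzyloxy)-4-methoxyphenyl]-5-hydroxy-6,8-dimethoxychromen-4-one | COc1c(OCc2ccccc2)cc(-c2cc(=O)c3c(O)c(OC)c(OCc4ccccc4)c(OC)c3o2)cc1OCc1ccccc1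
A2 | alternative 1 | ethyl 3-[3,5-bis(benzyloxy)-4-methoxyphenyl]-3-oxopropanoate | CCOC(=O)CC(=O)c1cc(OCc2ccccc2)c(OC)c(OCc2ccccc2)c1
A3 | alternative 2 | 2-[3,5-bis(benzyloxy)-4-methoxyphenyl]-5,7-dihydroxychromen-4-one | COc1c(OCc2ccccc2)cc(-c2cc(=O)c3c(O)cc(O)cc3o2)cc1OCc1ccccc1
A4 | alternative 2 | 2-[3,5-bis(benzyloxy)-4-methoxyphenyl]-6,8-dibromo-5,7-dihydroxychromen-4-one | COc1c(OCc2ccccc2)cc(-c2cc(=O)c3c(O)c(Br)c(O)c(Br)c3o2)cc1OCc1ccccc1
A5 | alternative 2 | 2-[3,5-bis(benzyloxy)-4-methoxyphenyl]-5,7-dihydroxy-6,8-dimethoxychromen-4-one | COc1c(OCc2ccccc2)cc(-c2cc(=O)c3c(O)c(OC)c(O)c(OC)c3o2)cc1OCc1ccccc1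
A6 | alternative 3 | 1-[2,4-bis(benzyloxy)-6-bromo-3,5-dimethoxyphenyl]-3-[3,5-bis(benzyloxy)-4-methoxyphenyl]propane-1,3-dione | COc1c(OCc2ccccc2)cc(C(=O)CC(=O)c2c(Br)c(OC)c(OCc3ccccc3)c(OC)c2OCc2ccccc2)cc1OCc1ccccc1
A7 | alternative 3 | 5,7-bis(benzyloxy)-2-[3,5-bis(benzyloxy)-4-methoxyphenyl]-6,8-dimethoxychromen-4-one | COc1c(OCc2ccccc2)cc(-c2cc(=O)c3c(OCc4ccccc4)c(OC)c(OCc4ccccc4)c(OC)c3o2)cc1OCc1ccccc1
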